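Take the settings and the steps first; the quick number you asked for follows from them.

all flasks: substrate 0.80 M

| charge | remark | time |
|---|---|---|
| eta | a single well-mixed tank run continuously and read at steady state, 800 s in it on average |  |
| gamma | everything together in a closed stirred flask, run for 80 s | 80 s |
| alpha | a single well-mixed tank run continuously and read at steady state, 80 s in it on average |  |

    substrate → ring (k1 = 0.0117 s⁻¹)
    2 substrate → open dimer (k2 = 0.0276 M⁻¹ s⁻¹)
    substrate + ring → side product (k3 = 0.0345 M⁻¹ s⁻¹)

- in percentages every species weighs as the substrate in it: one open dimer or side product counts as two
- two of one species on the left: rate k times its square, two consumed each time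
- the stated concentrations are those of everything mixed, before any reaction; amounts are the same in each set-up
- run time (gamma): 80 s

1. the set-up with the highest share of ring in all that became ring or open dimer or side product, at the outlet or at the end ("none" if the first two lie within 2 percentage points) (eta / gamma / alpha / none)
2. share of ring in all that became ring or open dimer or side product, at the outlet or at the end, eta
3. share of ring in all that became ring or open dimer or side product, at the outlet or at the end, gamma
4. share of ring in all that became ring or open dimer or side product, at the outlet or at the end, alpha

I work in fractions of the charge, with s for substrate left and r for ring. My quantity is the branch number b, a selectivity factor: the ring-forming constant over twice the dimerisation constant times the charge, which is the substrate used for ring over that used for open dimer at full charge, 0.265. At any s that ratio is b/s. Since b is below 1, substrate goes to open dimer faster than to ring at the start of gamma.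

Substrate cancels from ring made over ring lost, which is ρ/r with ρ = 0.424. So I freeze the side step's draw on substrate and lay its ring loss on afterwards. For gamma at 80 s:

s = 0.119

ring made, b·ln((1+b)/(b+s)) = 0.316

ring standing, ρ(1−exp(−made/ρ)) = 0.223

share, r/(1−s) = 25.3%

That leaves 0.565 in open dimer, more than ring. I have no hand figure for the tanks.

The forecast gives eta 25%, gamma 23.4%, alpha 23.9% and best none, on the ground that "The top two differ by about 1.1 points, under 2". Its gamma stands below mine.

The simulation gives eta 25.0%, gamma 23.4%, alpha 23.9% and best none.

In gamma at 80.0 s, ring stands at 21.3% and open dimer at 53.0%, against my 22.3% and 56.5% from b = 0.265. A neighbour of gamma charged with 0.20 M, at the same time, has b = 1.06. The same lines give s = 0.249, ring made 0.480 and ring standing 0.418. That neighbour ends with substrate at 21.9%, open dimer at 25.9% and ring at 40.6%, a share of 52.0%.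

All constants stand for no real mixture; the flask was simulated.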